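**Strategy**

The pyran ring is cut at both of its bonds to ring B, C4–C4a and O1–C8a, so that C2 arrives with its O1–C2 bond and configuration from (R)-linalool. In one palladium-catalysed operation a cyclic (Z)-alkenylboronic hemiester, an oxaborole holding O1, C2, C3 and C4, is stitched onto 2,3-dichloro-4-(SEM-oxy)benzaldehyde: Suzuki–Miyaura coupling at the chloride ortho to the formyl group, then C–O coupling of the released tertiary alkoxide at the neighbouring chloride. The step exploits the cis C3=C4 alkene of the pyran ring, which holds O1 and C4 over the adjacent carbons C8a and C4a of ring B. Aldol condensation, conjugate reduction and fluoride unmasking finish the dihydrochalcone.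

Key step: step 4

Remark on numbering: atoms follow the 2H-chromene (O1, C2, C3, C4, C4a, C5 to C8, C8a); ring B is the benzo ring of the chromene, ring A the 2,4-dihydroxyphenyl ketone ring; SEM = [2-(trimethylsilyl)ethoxy]methyl.
Assumption: commercial (R)-(−)-linalool of high enantiomeric purity is used, and the enantiomeric purity of the target mirrors it, because no bond to the stereocentre is made or broken in the route.
Assumption: 2,3-dichloro-4-hydroxybenzaldehyde, 2,4-dihydroxyacetophenone and dibutyl vinylboronate are taken as commercial.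
Remark: 2H-chromenes open photochemically at O1–C2, which would racemise C2, so compounds 10 to 16 are handled with exclusion of UV light.

**Step 1**
Reactants: 1 (R)-(−)-linalool
Product: 3 (3E,6R)-2,6-dimethylocta-3,7-diene-2,6-diol, via allylic hydroperoxide 2 (not isolated)
Conditions: O2, 5,10,15,20-tetraphenylporphyrin (cat.), visible light, CH2Cl2, 0 °C; then PPh3, rt; chromatography
Reagents that add atoms: dioxygen O=O
Why: Schenck ene reaction: singlet oxygen attacks only the electron-rich trisubstituted alkene (the vinyl group is inert) and abstraction of a C5 hydrogen gives the E-configured tertiary hydroperoxide 2 alongside its secondary regioisomer, so that phosphine reduction and chromatography should deliver 3 with the linalool stereocentre untouched.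

**Step 2**
Reactants: 3 (3E,6R)-2,6-dimethylocta-3,7-diene-2,6-diol
Product: 6 (5R)-5-[(2E)-4-hydroxy-4-methylpent-2-en-1-yl]-5-methyl-1,2-oxaborol-2(5H)-ol, via bis(vinylboronate) ester 4 (not isolated), via cyclic butyl boronate 5 (not isolated)
Conditions: CH2=CHB(On-Bu)2 (2.5 equiv), toluene, 50 °C, n-BuOH removed under reduced pressure; then second-generation Grubbs catalyst RuCl2(=CHPh)(PCy3)(SIMes) (5 mol%), CH2Cl2, 40 °C; then H2O, rt
Reagents that add atoms: dibutyl vinylboronate C=CB(OCCCC)OCCCC; water O
Why: Boron-tethered ring-closing metathesis: transesterification ties the vinylboron unit to the tertiary allylic oxygen, metathesis between the two terminal vinyl groups closes the five-membered oxaborole (which fixes the new C=C bond as Z) with loss of ethene, the hindered internal E-alkene is not expected to react, and water then cleaves the butyl ester and the side-chain boronate.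

**Step 3**
Reactants: 7 2,3-dichloro-4-hydroxybenzaldehyde
Product: 8 2,3-dichloro-4-{[2-(trimethylsilyl)ethoxy]methoxy}benzaldehyde
Conditions: SEMCl, K2CO3, DMF, 0 °C to rt
Reagents that add atoms: 2-(trimethylsilyl)ethoxymethyl chloride C[Si](C)(C)CCOCCl
Why: Williamson-type O-alkylation (SEM protection) of the acidic para-formyl phenoxide, needed because a free phenoxide would deactivate the adjacent chloride and compete for palladium in step 4.

**Step 4**
Reactants: 8 2,3-dichloro-4-{[2-(trimethylsilyl)ethoxy]methoxy}benzaldehyde; 6 (5R)-5-[(2E)-4-hydroxy-4-methylpent-2-en-1-yl]-5-methyl-1,2-oxaborol-2(5H)-ol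
Product: 10 (2R)-2-[(2E)-4-hydroxy-4-methylpent-2-en-1-yl]-2-methyl-8-{[2-(trimethylsilyl)ethoxy]methoxy}-2H-chromene-5-carbaldehyde, via Z-alkenyl chloroarene 9 (not isolated)
Conditions: Pd(OAc)2 (5 mol%), 2-di-tert-butylphosphino-2′,4′,6′-triisopropylbiphenyl (t-BuXPhos, 10 mol%), K3PO4·H2O (4 equiv), toluene, 60 °C then 100 °C
Reagents that add atoms: none
Why: Zerovalent palladium inserts first into the C–Cl bond ortho to the formyl group (future C4a), the oxaborole transfers its alkenyl carbon C4 with retention of the ring-enforced Z geometry, and hydrolysis of the resulting borate frees the tertiary alcohol in 9; a second oxidative addition at the neighbouring C–Cl bond (future C8a), alkoxide binding and C–O reductive elimination then give the chromene. The closest known reaction types are the Suzuki–Miyaura coupling of cyclic alkenylboronic hemiesters and the palladium-catalysed intramolecular O-arylation of tertiary alcohols (Buchwald–Hartwig etherification), run here in one pot with one catalyst. The pyran ring is closed at O1–C8a by reductive elimination from a seven-membered divalent arylpalladium alkoxide, a six-membered ring closure that the cis C3=C4 alkene preorganises. No new stereocentre is formed: C2 comes from (R)-linalool, no bond to it is made or broken, and the tertiary alkoxide has no β-hydrogen to lose. The step needs site selectivity between the two chlorides, secured by activation of the C4a chloride by the ortho formyl group and deactivation of the C8a chloride by the ortho alkoxy group, and the right order of events, secured by the oxygen being tied to boron until transmetalation is over.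

**Step 5**
Reactants: 11 1-(2,4-dihydroxyphenyl)ethan-1-one
Product: 12 1-[2,4-bis({[2-(trimethylsilyl)ethoxy]methoxy})phenyl]ethan-1-one
Conditions: SEMCl (2.4 equiv), NaH, DMF, 0 °C to rt
Reagents that add atoms: 2-(trimethylsilyl)ethoxymethyl chloride C[Si](C)(C)CCOCCl
Why: Double O-alkylation (SEM protection) of both phenoxides, NaH being strong enough to break the hydrogen bond of the ortho-hydroxy ketone.

**Step 6**
Reactants: 10 (2R)-2-[(2E)-4-hydroxy-4-methylpent-2-en-1-yl]-2-methyl-8-{[2-(trimethylsilyl)ethoxy]methoxy}-2H-chromene-5-carbaldehyde; 12 1-[2,4-bis({[2-(trimethylsilyl)ethoxy]methoxy})phenyl]ethan-1-one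
Product: 14 (2E)-1-[2,4-bis({[2-(trimethylsilyl)ethoxy]methoxy})phenyl]-3-[(2R)-2-[(2E)-4-hydroxy-4-methylpent-2-en-1-yl]-2-methyl-8-{[2-(trimethylsilyl)ethoxy]methoxy}-2H-chromen-5-yl]prop-2-en-1-one, via aldol adduct 13 (not isolated)
Conditions: KOH, EtOH/THF, rt
Reagents that add atoms: none
Why: Claisen–Schmidt aldol condensation: the enolate of methyl ketone 12 adds to the non-enolisable aldehyde 10 and E1cB dehydration of 13 gives the E-enone, the SEM ethers, the chromene and the tertiary alcohol being stable to hydroxide.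

**Step 7**
Reactants: 14 (2E)-1-[2,4-bis({[2-(trimethylsilyl)ethoxy]methoxy})phenyl]-3-[(2R)-2-[(2E)-4-hydroxy-4-methylpent-2-en-1-yl]-2-methyl-8-{[2-(trimethylsilyl)ethoxy]methoxy}-2H-chromen-5-yl]prop-2-en-1-one
Product: 15 1-[2,4-bis({[2-(trimethylsilyl)ethoxy]methoxy})phenyl]-3-[(2R)-2-[(2E)-4-hydroxy-4-methylpent-2-en-1-yl]-2-methyl-8-{[2-(trimethylsilyl)ethoxy]methoxy}-2H-chromen-5-yl]propan-1-one
Conditions: [(Ph3P)CuH]6 (Stryker's reagent), toluene, H2O (2 equiv), rt
Reagents that add atoms: none
Why: Conjugate reduction with Stryker's reagent: hydride is delivered from copper to the β-carbon of the enone only and water protonates the copper enolate, so the unactivated chromene and side-chain alkenes and the ketone should survive.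

**Step 8**
Reactants: 15 1-[2,4-bis({[2-(trimethylsilyl)ethoxy]methoxy})phenyl]-3-[(2R)-2-[(2E)-4-hydroxy-4-methylpent-2-en-1-yl]-2-methyl-8-{[2-(trimethylsilyl)ethoxy]methoxy}-2H-chromen-5-yl]propan-1-one
Product: 16 1-(2,4-dihydroxyphenyl)-3-[(2R)-8-hydroxy-2-[(2E)-4-hydroxy-4-methylpent-2-en-1-yl]-2-methyl-2H-chromen-5-yl]propan-1-one
Conditions: TBAF (excess), ethylenediamine, THF, 60 °C; then aq. NH4Cl
Reagents that add atoms: none
Why: Fluoride-induced fragmentation of the three SEM ethers (attack at silicon, loss of ethene and formaldehyde, phenoxide as leaving group) under acid-free conditions that should spare the tertiary allylic alcohol and the 2H-chromene, ethylenediamine trapping the formaldehyde.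

**Compound list**

1 | (R)-(−)-linalool, (3R)-3,7-dimethylocta-1,6-dien-3-ol | C=C[C@](C)(O)CCC=C(C)C | starting material
2 | (3E,6R)-6-hydroxy-2,6-dimethylocta-3,7-dien-2-yl hydroperoxide (not isolated) | C=C[C@](C)(O)C/C=C/C(C)(C)OO | intermediate
3 | (3E,6R)-2,6-dimethylocta-3,7-diene-2,6-diol | C=C[C@](C)(O)C/C=C/C(C)(C)O | intermediate
4 | bis(butyl vinylboronate) ester of diol 3 (not isolated) | C=C[C@](C)(OB(C=C)OCCCC)C/C=C/C(C)(C)OB(C=C)OCCCC | intermediate
5 | (5R)-2-butoxy-5-methyl-2,5-dihydro-1,2-oxaborole bearing the (2E)-4-methylpent-2-en-1-yl chain as its butyl vinylboronate ester (not isolated) | CCCCOB1C=C[C@](C)(O1)C/C=C/C(C)(C)OB(C=C)OCCCC | intermediate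
6 | (5R)-5-[(2E)-4-hydroxy-4-methylpent-2-en-1-yl]-5-methyl-1,2-oxaborol-2(5H)-ol | OB1C=C[C@](C)(O1)C/C=C/C(C)(C)O | intermediate
7 | 2,3-dichloro-4-hydroxybenzaldehyde | O=Cc1ccc(O)c(Cl)c1Cl | starting material
8 | 2,3-dichloro-4-{[2-(trimethylsilyl)ethoxy]methoxy}benzaldehyde | O=Cc1ccc(OCOCC[Si](C)(C)C)c(Cl)c1Cl | intermediate
9 | 3-chloro-2-[(1Z,3R,5E)-3,7-dihydroxy-3,7-dimethylocta-1,5-dien-1-yl]-4-{[2-(trimethylsilyl)ethoxy]methoxy}benzaldehyde (not isolated) | O=Cc1ccc(OCOCC[Si](C)(C)C)c(Cl)c1/C=C\[C@](C)(O)C/C=C/C(C)(C)O | intermediate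
10 | (2R)-2-[(2E)-4-hydroxy-4-methylpent-2-en-1-yl]-2-methyl-8-{[2-(trimethylsilyl)ethoxy]methoxy}-2H-chromene-5-carbaldehyde | CC(C)(O)/C=C/C[C@]1(C)C=Cc2c(C=O)ccc(OCOCC[Si](C)(C)C)c2O1 | intermediate
11 | 1-(2,4-dihydroxyphenyl)ethan-1-one (2,4-dihydroxyacetophenone) | CC(=O)c1ccc(O)cc1O | starting material
12 | 1-[2,4-bis({[2-(trimethylsilyl)ethoxy]methoxy})phenyl]ethan-1-one | CC(=O)c1ccc(OCOCC[Si](C)(C)C)cc1OCOCC[Si](C)(C)C | intermediate
13 | 1-[2,4-bis(SEM-oxy)phenyl]-3-hydroxy-3-[(2R)-2-[(2E)-4-hydroxy-4-methylpent-2-en-1-yl]-2-methyl-8-(SEM-oxy)-2H-chromen-5-yl]propan-1-one, aldol adduct, both carbinol epimers (not isolated) | CC(C)(O)/C=C/C[C@]1(C)C=Cc2c(C(O)CC(=O)c3ccc(OCOCC[Si](C)(C)C)cc3OCOCC[Si](C)(C)C)ccc(OCOCC[Si](C)(C)C)c2O1 | intermediate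
14 | (2E)-1-[2,4-bis(SEM-oxy)phenyl]-3-[(2R)-2-[(2E)-4-hydroxy-4-methylpent-2-en-1-yl]-2-methyl-8-(SEM-oxy)-2H-chromen-5-yl]prop-2-en-1-one | CC(C)(O)/C=C/C[C@]1(C)C=Cc2c(/C=C/C(=O)c3ccc(OCOCC[Si](C)(C)C)cc3OCOCC[Si](C)(C)C)ccc(OCOCC[Si](C)(C)C)c2O1 | intermediate
15 | 1-[2,4-bis(SEM-oxy)phenyl]-3-[(2R)-2-[(2E)-4-hydroxy-4-methylpent-2-en-1-yl]-2-methyl-8-(SEM-oxy)-2H-chromen-5-yl]propan-1-one | CC(C)(O)/C=C/C[C@]1(C)C=Cc2c(CCC(=O)c3ccc(OCOCC[Si](C)(C)C)cc3OCOCC[Si](C)(C)C)ccc(OCOCC[Si](C)(C)C)c2O1 | intermediate
16 | 1-(2,4-dihydroxyphenyl)-3-[(2R)-8-hydroxy-2-[(2E)-4-hydroxy-4-methylpent-2-en-1-yl]-2-methyl-2H-chromen-5-yl]propan-1-one (CNP0311864.1) | CC(C)(O)/C=C/C[C@]1(C)C=Cc2c(CCC(=O)c3ccc(O)cc3O)ccc(O)c2O1 | target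

**Step count and risks**

Total step count: 8. Longest linear sequence: 6 steps (steps 1, 2, 4, 6, 7, 8, from (R)-linalool).

Steps most likely to fail:

Step 4. The second oxidative addition, at an electron-rich chloride flanked by two ortho substituents, may be too slow, so that the cascade stalls at 9 or the chloride is hydrolysed; the first oxidative addition may also fail to distinguish the two chlorides cleanly. The fallback sets out from 6 and comes back at 10, and lets the leaving groups rather than ring electronics fix the order of the two couplings. Commercial 2-bromo-3-hydroxy-4-methoxybenzaldehyde F1 is demethylated (BBr3, CH2Cl2) to 2-bromo-3,4-dihydroxybenzaldehyde F2. The more acidic hydroxyl para to the formyl group is protected (SEMCl, 1 equiv K2CO3, DMF) to give 2-bromo-3-hydroxy-4-{[2-(trimethylsilyl)ethoxy]methoxy}benzaldehyde F3. Triflation (Tf2O, pyridine, CH2Cl2) gives 2-bromo-3-formyl-6-{[2-(trimethylsilyl)ethoxy]methoxy}phenyl trifluoromethanesulfonate F4. Coupling of F4 with 6 under the conditions of step 4 should engage the bromide at C4a first and close the ring at the far more reactive triflate at C8a, giving 10.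

Step 2. Tethering of the hindered tertiary alcohol to boron may be incomplete or reversible, so that ring closure is slow and catalyst decay or metathesis at the side-chain alkene takes over. The fallback sets out from 3 and comes back at 10, and uses an irreversible silicon tether. Silylation of both hydroxyls (ClSiMe2CH=CH2, imidazole, DMF) gives the bis(dimethylvinylsilyl) ether F5. Ring-closing metathesis with the molybdenum alkylidene Mo(=CHCMe2Ph)(=N-2,6-i-Pr2C6H3)[OCMe(CF3)2]2 (benzene, rt) gives (5R)-2,2,5-trimethyl-5-[(2E)-4-methyl-4-{[dimethyl(vinyl)silyl]oxy}pent-2-en-1-yl]-2,5-dihydro-1,2-oxasilole F6. Fluoride-activated Hiyama–Denmark coupling of F6 with 8 (Pd(OAc)2, t-BuXPhos, TBAF, THF; then K3PO4, toluene, 100 °C) should pass through 9 once both Si–O bonds are cleaved and close to 10 in the same pot.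

Step 1. The ene reaction abstracts hydrogen from the terminal methyl group about as readily as from C5, so a large part of the material is expected to end as the regioisomeric secondary hydroperoxide. The fallback sets out from 1 and comes back at 3, and oxidises the side chain site-selectively in three stages. Buffered epoxidation of the trisubstituted alkene (mCPBA, NaHCO3, CH2Cl2, 0 °C) gives (3R)-5-(3,3-dimethyloxiran-2-yl)-3-methylpent-1-en-3-ol F7. Opening at the less hindered epoxide carbon with PhSeNa (PhSeSePh, NaBH4, EtOH) gives (6R)-2,6-dimethyl-3-(phenylselanyl)oct-7-ene-2,6-diol F8. Oxidation (H2O2, THF, 0 °C to rt) and syn elimination of the selenoxide, which can only run away from the fully substituted carbinol carbon, should give 3 as the E-alkene.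

**Further compounds**

F1 | step 4 | 2-bromo-3-hydroxy-4-methoxybenzaldehyde | COc1ccc(C=O)c(Br)c1O
F2 | step 4 | 2-bromo-3,4-dihydroxybenzaldehyde | O=Cc1ccc(O)c(O)c1Br
F3 | step 4 | 2-bromo-3-hydroxy-4-{[2-(trimethylsilyl)ethoxy]methoxy}benzaldehyde | O=Cc1ccc(OCOCC[Si](C)(C)C)c(O)c1Br
F4 | step 4 | 2-bromo-3-formyl-6-{[2-(trimethylsilyl)ethoxy]methoxy}phenyl trifluoromethanesulfonate | O=Cc1ccc(OCOCC[Si](C)(C)C)c(OS(=O)(=O)C(F)(F)F)c1Br
F5 | step 2 | bis(dimethylvinylsilyl) ether of (3E,6R)-2,6-dimethylocta-3,7-diene-2,6-diol | C=C[C@](C)(O[Si](C)(C)C=C)C/C=C/C(C)(C)O[Si](C)(C)C=C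
F6 | step 2 | (5R)-2,2,5-trimethyl-5-[(2E)-4-methyl-4-{[dimethyl(vinyl)silyl]oxy}pent-2-en-1-yl]-2,5-dihydro-1,2-oxasilole | C[Si]1(C)C=C[C@](C)(O1)C/C=C/C(C)(C)O[Si](C)(C)C=C
F7 | step 1 | (3R)-5-(3,3-dimethyloxiran-2-yl)-3-methylpent-1-en-3-ol (6,7-epoxylinalool, both epoxide epimers) | C=C[C@](C)(O)CCC1OC1(C)C
F8 | step 1 | (6R)-2,6-dimethyl-3-(phenylselanyl)oct-7-ene-2,6-diol (both selenide epimers) | C=C[C@](C)(O)CCC([Se]c1ccccc1)C(C)(C)O
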